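**Plan**
Retrosynthetic cuts, in order: the propenyl C=C at C5 (olefination of an aldehyde), the C7–OMe bond (aryl C–O coupling), the two benzo-ring bonds C7–C7a and C3a–C4, and last the C2–C3 bond (crotylation of an aryl aldehyde).
Enabling feature: O1–C7a=C3a of the dihydrobenzofuran is the O–C=C of the silyl ketene acetal of a 4-methyl-5-aryl γ-lactone, and C4–C7 with their substituents (H, CO2Me → propenyl, H, Br → OMe) are C6–C3 of a 3,5-disubstituted 2-pyrone.
Forward order: the oxygen ring is made first as the trans γ-lactone, the benzene ring is then grown onto it by pyrone [4+2] addition, CO2 loss and silanol loss, and the 7-OMe and the E-propenyl group are finished last.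
Stereochemistry: C2 and C3 both come from one catalyst-controlled anti-crotylboration of 3,4,5-trimethoxybenzaldehyde (closed chair transition state, Re face); no later step touches them.

Key step: step 6

Assumption: (R)-TRIP is taken to deliver (E)-crotyl pinacolboronate to the Re face of the aryl aldehyde, as it does with benzaldehyde; the route needs this Re-face anti mode, whichever catalyst enantiomer provides it.

**Route**

Step 1
Reactants: 1 3,4,5-trimethoxybenzaldehyde; 2 (E)-crotylboronic acid pinacol ester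
Product: 4 (1R,2R)-2-methyl-1-(3,4,5-trimethoxyphenyl)but-3-en-1-ol, via pinacol borate ester 3 (not isolated)
Conditions: (R)-TRIP (5 mol%), toluene, −30 → 0 °C; aq. NaHCO3 work-up
Reagents that add atoms: none
Why: Chiral phosphoric acid-catalysed crotylboration through a closed six-membered chair transition state, in which the E geometry of the boronate gives the anti relationship and the catalyst exposes the aldehyde Re face, so that the carbinol carbon (future C2) and the methyl-bearing carbon (future C3) are both set R in one step.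

Step 2
Reactants: 4 (1R,2R)-2-methyl-1-(3,4,5-trimethoxyphenyl)but-3-en-1-ol
Product: 6 (1R,2R)-2-methyl-1-(3,4,5-trimethoxyphenyl)butane-1,4-diol, via alkyl-9-BBN adduct 5 (not isolated)
Conditions: 9-BBN (2.5 equiv), THF, 0 °C → rt; then 3 M NaOH, 30% H2O2, 0 °C → rt
Reagents that add atoms: hydrogen peroxide, OO
Why: Hydroboration–oxidation, in which the bulky borane places boron on the terminal alkene carbon only and alkaline peroxide replaces it by hydroxyl without touching the two stereocentres (the excess reagent covers the free hydroxyl).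

Step 3
Reactants: 6 (1R,2R)-2-methyl-1-(3,4,5-trimethoxyphenyl)butane-1,4-diol
Product: 9 (4R,5R)-4-methyl-5-(3,4,5-trimethoxyphenyl)oxolan-2-one, via hydroxy aldehyde 7 (not isolated), via lactol 8 (not isolated)
Conditions: TEMPO (20 mol%), PhI(OAc)2 (2.5 equiv), CH2Cl2, rt
Reagents that add atoms: none
Why: Oxoammonium oxidation is much faster at the primary than at the secondary benzylic alcohol, the hydroxy aldehyde closes to the five-membered lactol and this is oxidised on to the trans γ-lactone (oxidative lactonisation of a 1,4-diol).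

Step 4
Reactants: 9 (4R,5R)-4-methyl-5-(3,4,5-trimethoxyphenyl)oxolan-2-one
Product: 11 tert-butyl{[(4R,5R)-4-methyl-5-(3,4,5-trimethoxyphenyl)-4,5-dihydrofuran-2-yl]oxy}dimethylsilane, via lithium enolate 10 (not isolated)
Conditions: LDA, THF, −78 °C; TBSCl, DMPU, −78 → 0 °C; pentane, filtration, concentration (used without chromatography)
Reagents that add atoms: tert-butyldimethylsilyl chloride (TBSCl), CC(C)(C)[Si](C)(C)Cl
Why: Kinetic deprotonation of the lactone α-CH2 and O-silylation of the lithium enolate in the presence of DMPU give the cyclic silyl ketene acetal, while the non-enolisable C4 and C5 stay R,R.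

Step 5
Reactants: 12 methyl coumalate
Product: 14 methyl 3-bromo-2-oxo-2H-pyran-5-carboxylate, via dibromide adduct 13 (not isolated)
Conditions: Br2, CH2Cl2, 0 °C → rt; then Et3N, 0 °C
Reagents that add atoms: bromine, BrBr
Why: Electrophilic bromination of the 2-pyrone by addition–elimination, in which bromine adds at the C3=C4 bond (C5 is blocked by the ester) and triethylamine removes the acidic C3–H with loss of bromide to restore the pyrone with bromine at C3.

Step 6
Reactants: 11 tert-butyl{[(4R,5R)-4-methyl-5-(3,4,5-trimethoxyphenyl)-4,5-dihydrofuran-2-yl]oxy}dimethylsilane; 14 methyl 3-bromo-2-oxo-2H-pyran-5-carboxylate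
Product: 17 methyl (2R,3R)-7-bromo-3-methyl-2-(3,4,5-trimethoxyphenyl)-2,3-dihydro-1-benzofuran-5-carboxylate, via bridged lactone cycloadduct 15 (not isolated), via cyclohexadienyl silyl ketal 16 (not isolated)
Conditions: 11 (1.3 equiv), toluene, rt then 100 °C (−CO2); then DBU (1.2 equiv), rt
Reagents that add atoms: none
Why: Inverse-electron-demand Diels–Alder addition of the electron-rich C=C of 11 across C3 and C6 of the electron-poor pyrone 14 (the nucleophilic CH carbon, future C3a, to C6; the ketal carbon, future C7a, to the bromine-bearing C3) should give the bridged lactone 15, which loses CO2 by retro-[4+2] to diene 16; DBU then removes the ester-acidified C3a–H and the silanolate leaves from C7a (E1cB), so the ring aromatises with O1 in place. The closest known reaction type is the benzannulation of coumalates and other electron-poor 2-pyrones with ketene acetals, which gives alkoxybenzoates by the same cycloaddition, CO2 extrusion and loss of an alcohol. The benzene ring, the only ring formed, closes by intermolecular [4+2] cycloaddition, both of its new bonds (C3a–C4 and C7–C7a) coming from that event, and becomes aromatic through the two eliminations. No lasting stereocentre is created: the four sp3 centres of 15 are erased on aromatisation, so facial and endo/exo selectivity do not matter, and C2 and C3 lie outside the reacting π system and carry no acidic hydrogen, so the trans R,R pair is carried through. The step needs the regiochemistry that puts O1 para to the ester and ortho to bromine, which the polarised ketene acetal and the large LUMO coefficient at pyrone C6 secure, and it needs silanol rather than the ring alkoxide to leave, which the better nucleofugality of the silanolate and the fluoride-free basic finish favour.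

Step 7
Reactants: 17 methyl (2R,3R)-7-bromo-3-methyl-2-(3,4,5-trimethoxyphenyl)-2,3-dihydro-1-benzofuran-5-carboxylate
Product: 18 methyl (2R,3R)-7-methoxy-3-methyl-2-(3,4,5-trimethoxyphenyl)-2,3-dihydro-1-benzofuran-5-carboxylate
Conditions: NaOMe (5 equiv), CuI (20 mol%), DMF/MeOH, 110 °C
Reagents that add atoms: sodium methoxide, C[O-].[Na+]
Why: Ullmann-type copper(I)-catalysed C–O coupling of an aryl bromide with methoxide, well established for bromides ortho to an oxygen substituent; the methyl ester only exchanges degenerately with methoxide and neither stereocentre carries an acidic hydrogen.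

Step 8
Reactants: 18 methyl (2R,3R)-7-methoxy-3-methyl-2-(3,4,5-trimethoxyphenyl)-2,3-dihydro-1-benzofuran-5-carboxylate
Product: 19 [(2R,3R)-7-methoxy-3-methyl-2-(3,4,5-trimethoxyphenyl)-2,3-dihydro-1-benzofuran-5-yl]methanol
Conditions: LiAlH4, THF, 0 °C; H2O/NaOH work-up
Reagents that add atoms: none
Why: Hydride reduction of the aryl ester to the benzylic alcohol; the aryl ethers and the benzylic C–O bond of the dihydrofuran are inert to LiAlH4 at 0 °C.

Step 9
Reactants: 19 [(2R,3R)-7-methoxy-3-methyl-2-(3,4,5-trimethoxyphenyl)-2,3-dihydro-1-benzofuran-5-yl]methanol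
Product: 20 (2R,3R)-7-methoxy-3-methyl-2-(3,4,5-trimethoxyphenyl)-2,3-dihydro-1-benzofuran-5-carbaldehyde
Conditions: activated MnO2, CH2Cl2, rt
Reagents that add atoms: none
Why: Activated MnO2 oxidises benzylic alcohols to aldehydes under neutral conditions without over-oxidation, so the acid-sensitive benzylic ether is not at risk.

Step 10
Reactants: 20 (2R,3R)-7-methoxy-3-methyl-2-(3,4,5-trimethoxyphenyl)-2,3-dihydro-1-benzofuran-5-carbaldehyde; 21 5-(ethylsulfonyl)-1-phenyl-1H-tetrazole
Product: 24 (2R,3R)-7-methoxy-3-methyl-5-[(E)-prop-1-en-1-yl]-2-(3,4,5-trimethoxyphenyl)-2,3-dihydro-1-benzofuran, via potassium sulfonyl carbanion 22 (not isolated), via β-alkoxy sulfone 23 (not isolated)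
Conditions: KHMDS, DME, −60 °C → rt; aq. NH4Cl
Reagents that add atoms: none
Why: Julia–Kocienski olefination, in which the metallated sulfone adds to the aldehyde and the alkoxide undergoes Smiles rearrangement with loss of SO2 and the tetrazolone, a sequence that with potassium in DME should favour the E alkene and leaves the base-stable stereocentres alone.

**Compound list**
1 | 3,4,5-trimethoxybenzaldehyde | COc1cc(C=O)cc(OC)c1OC | starting material
2 | (E)-crotylboronic acid pinacol ester | C/C=C/CB1OC(C)(C)C(C)(C)O1 | starting material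
3 | 2-{[(1R,2R)-2-methyl-1-(3,4,5-trimethoxyphenyl)but-3-en-1-yl]oxy}-4,4,5,5-tetramethyl-1,3,2-dioxaborolane (pinacol borate ester) | C=C[C@@H](C)[C@H](c1cc(OC)c(OC)c(OC)c1)OB1OC(C)(C)C(C)(C)O1 | intermediate
4 | (1R,2R)-2-methyl-1-(3,4,5-trimethoxyphenyl)but-3-en-1-ol (anti) | C=C[C@@H](C)[C@H](c1cc(OC)c(OC)c(OC)c1)O | intermediate
5 | (1R,2R)-4-(9-borabicyclo[3.3.1]nonan-9-yl)-2-methyl-1-(3,4,5-trimethoxyphenyl)butan-1-ol (alkyl-9-BBN adduct) | C1CC2CCCC(C1)B2CC[C@@H](C)[C@H](c1cc(OC)c(OC)c(OC)c1)O | intermediate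
6 | (1R,2R)-2-methyl-1-(3,4,5-trimethoxyphenyl)butane-1,4-diol | OCC[C@@H](C)[C@H](c1cc(OC)c(OC)c(OC)c1)O | intermediate
7 | (3R,4R)-4-hydroxy-3-methyl-4-(3,4,5-trimethoxyphenyl)butanal (hydroxy aldehyde) | O=CC[C@@H](C)[C@H](c1cc(OC)c(OC)c(OC)c1)O | intermediate
8 | (4R,5R)-4-methyl-5-(3,4,5-trimethoxyphenyl)oxolan-2-ol (lactol, anomers) | OC1C[C@@H](C)[C@H](c2cc(OC)c(OC)c(OC)c2)O1 | intermediate
9 | (4R,5R)-4-methyl-5-(3,4,5-trimethoxyphenyl)oxolan-2-one (trans γ-lactone) | O=C1C[C@@H](C)[C@H](c2cc(OC)c(OC)c(OC)c2)O1 | intermediate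
10 | lithium (4R,5R)-4-methyl-5-(3,4,5-trimethoxyphenyl)-4,5-dihydrofuran-2-olate (lithium enolate) | [Li]OC1=C[C@@H](C)[C@H](c2cc(OC)c(OC)c(OC)c2)O1 | intermediate
11 | tert-butyl{[(4R,5R)-4-methyl-5-(3,4,5-trimethoxyphenyl)-4,5-dihydrofuran-2-yl]oxy}dimethylsilane | CC(C)(C)[Si](C)(C)OC1=C[C@@H](C)[C@H](c2cc(OC)c(OC)c(OC)c2)O1 | intermediate
12 | methyl coumalate (methyl 2-oxo-2H-pyran-5-carboxylate) | COC(=O)C1=COC(=O)C=C1 | starting material
13 | methyl 3,4-dibromo-2-oxo-3,4-dihydro-2H-pyran-5-carboxylate (dibromide adduct) | COC(=O)C1=COC(=O)C(Br)C1Br | intermediate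
14 | methyl 3-bromo-2-oxo-2H-pyran-5-carboxylate | COC(=O)C1=COC(=O)C(Br)=C1 | intermediate
15 | methyl 4-bromo-3-oxo-2-oxabicyclo[2.2.2]oct-5-ene-6-carboxylate fused at C7–C8 to the (2R,3R)-3-methyl-2-aryl-oxolane ring, OTBS on the ring-fusion ketal carbon (bridged lactone cycloadduct; new centres not assigned) | COC(=O)C1=CC2(Br)C(=O)OC1C1[C@@H](C)[C@H](c3cc(OC)c(OC)c(OC)c3)OC12O[Si](C)(C)C(C)(C)C | intermediate
16 | methyl (2R,3R)-7-bromo-7a-[(tert-butyldimethylsilyl)oxy]-3-methyl-2-(3,4,5-trimethoxyphenyl)-2,3,3a,7a-tetrahydro-1-benzofuran-5-carboxylate (cyclohexadienyl silyl ketal; 3a and 7a not assigned) | COC(=O)C1=CC2[C@@H](C)[C@H](c3cc(OC)c(OC)c(OC)c3)OC2(O[Si](C)(C)C(C)(C)C)C(Br)=C1 | intermediate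
17 | methyl (2R,3R)-7-bromo-3-methyl-2-(3,4,5-trimethoxyphenyl)-2,3-dihydro-1-benzofuran-5-carboxylate | COC(=O)c1cc(Br)c2c(c1)[C@@H](C)[C@H](c1cc(OC)c(OC)c(OC)c1)O2 | intermediate
18 | methyl (2R,3R)-7-methoxy-3-methyl-2-(3,4,5-trimethoxyphenyl)-2,3-dihydro-1-benzofuran-5-carboxylate | COC(=O)c1cc(OC)c2c(c1)[C@@H](C)[C@H](c1cc(OC)c(OC)c(OC)c1)O2 | intermediate
19 | [(2R,3R)-7-methoxy-3-methyl-2-(3,4,5-trimethoxyphenyl)-2,3-dihydro-1-benzofuran-5-yl]methanol | OCc1cc(OC)c2c(c1)[C@@H](C)[C@H](c1cc(OC)c(OC)c(OC)c1)O2 | intermediate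
20 | (2R,3R)-7-methoxy-3-methyl-2-(3,4,5-trimethoxyphenyl)-2,3-dihydro-1-benzofuran-5-carbaldehyde | O=Cc1cc(OC)c2c(c1)[C@@H](C)[C@H](c1cc(OC)c(OC)c(OC)c1)O2 | intermediate
21 | 5-(ethylsulfonyl)-1-phenyl-1H-tetrazole | CCS(=O)(=O)c1nnnn1-c1ccccc1 | starting material
22 | potassium 1-[(1-phenyl-1H-tetrazol-5-yl)sulfonyl]ethan-1-ide (potassium sulfonyl carbanion) | C[CH-]S(=O)(=O)c1nnnn1-c1ccccc1.[K+] | intermediate
23 | potassium 1-[(2R,3R)-7-methoxy-3-methyl-2-(3,4,5-trimethoxyphenyl)-2,3-dihydro-1-benzofuran-5-yl]-2-[(1-phenyl-1H-tetrazol-5-yl)sulfonyl]propan-1-olate (β-alkoxy sulfone; new centres not assigned) | CC(C([O-])c1cc(OC)c2c(c1)[C@@H](C)[C@H](c1cc(OC)c(OC)c(OC)c1)O2)S(=O)(=O)c1nnnn1-c1ccccc1.[K+] | intermediate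
24 | (2R,3R)-7-methoxy-3-methyl-5-[(E)-prop-1-en-1-yl]-2-(3,4,5-trimethoxyphenyl)-2,3-dihydro-1-benzofuran | C/C=C/c1cc(OC)c2c(c1)[C@@H](C)[C@H](c1cc(OC)c(OC)c(OC)c1)O2 | target

**Count**
Total steps: 10. Longest linear sequence: 9 steps (steps 1–4 and 6–10, from 3,4,5-trimethoxybenzaldehyde); step 5 is a one-step side branch.

**Steps most likely to fail**

Step 6. The aromatisation may take the wrong course, with the ring alkoxide leaving from C7a instead of the silanolate, or it may stall at the diene stage. The fallback gives up keeping the lactone oxygen on C7a and re-forms the O1–C2 bond instead. It sets out from 11 and 14, which are combined as before up to the non-isolated diene 16. Dilute HCl in THF should then hydrolyse the silyl ketal, and the resulting dienone should tautomerise to the phenol methyl 3-bromo-4-hydroxy-5-[(1R,2R)-1-hydroxy-1-(3,4,5-trimethoxyphenyl)propan-2-yl]benzoate F1. Acid-catalysed cyclodehydration of F1 (cat. p-TsOH, CH2Cl2, 0 °C) through the trimethoxybenzylic cation should close the ring to the favoured trans isomer with C3 untouched. The route is rejoined at 17.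

Step 7. The coupling may be slow at the bromide flanked by O1, so that protodebromination or saponification in hot methoxide competes. The fallback installs the oxygen through boron. It sets out from 17: Miyaura borylation (B2pin2, Pd(dppf)Cl2, KOAc, dioxane, 90 °C) should give methyl (2R,3R)-3-methyl-7-(4,4,5,5-tetramethyl-1,3,2-dioxaborolan-2-yl)-2-(3,4,5-trimethoxyphenyl)-2,3-dihydro-1-benzofuran-5-carboxylate F2. Oxidation (NaBO3·4H2O, THF/H2O) should give the phenol methyl (2R,3R)-7-hydroxy-3-methyl-2-(3,4,5-trimethoxyphenyl)-2,3-dihydro-1-benzofuran-5-carboxylate F3. O-Methylation (MeI, K2CO3, acetone) brings the route back at 18.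

Step 10. The olefination may give insufficient E/Z selectivity, leaving a Z isomer that is hard to separate. The fallback replaces olefination by carbonyl addition and elimination under thermodynamic control. It sets out from 20: EtMgBr (THF, 0 °C) should give 1-[(2R,3R)-7-methoxy-3-methyl-2-(3,4,5-trimethoxyphenyl)-2,3-dihydro-1-benzofuran-5-yl]propan-1-ol F4 as a mixture of carbinol epimers. Acid-catalysed dehydration (cat. p-TsOH, toluene, 60 °C) through the cation para to O1 should give the conjugated E-propenyl arene, so the route comes back at 24.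

**Further compounds**
F1 | step 6 | methyl 3-bromo-4-hydroxy-5-[(1R,2R)-1-hydroxy-1-(3,4,5-trimethoxyphenyl)propan-2-yl]benzoate | COC(=O)c1cc(Br)c(O)c(c1)[C@@H](C)[C@H](c1cc(OC)c(OC)c(OC)c1)O
F2 | step 7 | methyl (2R,3R)-3-methyl-7-(4,4,5,5-tetramethyl-1,3,2-dioxaborolan-2-yl)-2-(3,4,5-trimethoxyphenyl)-2,3-dihydro-1-benzofuran-5-carboxylate | COC(=O)c1cc(B3OC(C)(C)C(C)(C)O3)c2c(c1)[C@@H](C)[C@H](c1cc(OC)c(OC)c(OC)c1)O2
F3 | step 7 | methyl (2R,3R)-7-hydroxy-3-methyl-2-(3,4,5-trimethoxyphenyl)-2,3-dihydro-1-benzofuran-5-carboxylate | COC(=O)c1cc(O)c2c(c1)[C@@H](C)[C@H](c1cc(OC)c(OC)c(OC)c1)O2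
F4 | step 10 | 1-[(2R,3R)-7-methoxy-3-methyl-2-(3,4,5-trimethoxyphenyl)-2,3-dihydro-1-benzofuran-5-yl]propan-1-ol (carbinol epimers) | CCC(O)c1cc(OC)c2c(c1)[C@@H](C)[C@H](c1cc(OC)c(OC)c(OC)c1)O2
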